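## Retrosynthetic overview

1. The only stereocentre (C2, S) is set by a Rh-catalysed enantioselective 1,4-addition of the B-ring arylboronic acid 7 to the protected chromone 9, which disconnects the C2–aryl bond.
2. Boronic acid 7 comes from 2,4,6-tribromoanisole by three successive halogen–metal exchanges: ortho (prenyl), ortho (prenal addition, then dehydration to the E-diene), para (borylation).
3. No ring is formed in the route. The A/C chromone bicycle and the B-ring arene are bought intact; the chromone C2=C3 is saturated in the coupling step.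
4. Phenol protection is TBS, removed last under buffered fluoride so the diene sees no strong acid and the flavanone sees no base.

Assumption: the (S)-ligand gives the (2S) product, by analogy with (S)-BINAP giving (S)-3-arylcyclohexanones; this has not been verified for this substrate, and if the measured sense is opposite the (R)-ligand is used with no other change.

## Route

**Step 1**
Reactants: 1 (2,4,6-tribromoanisole), 2 (prenyl bromide)
Product: 3, 1,5-dibromo-2-methoxy-3-(3-methylbut-2-en-1-yl)benzene
Conditions: i-PrMgCl·LiCl (1.05 equiv), THF, −20 °C; then CuI (10 mol %), 2 (1.2 equiv), −20 °C → rt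
Reagents that add atoms: prenyl bromide (2), CC(C)=CCBr
Why: Br/Mg exchange stops after one exchange and occurs ortho to OMe (inductive/chelation stabilisation), and the Cu-catalysed allylic substitution attacks the unhindered primary carbon of prenyl bromide to give the linear prenyl arene.

**Step 2**
Reactants: 3, 4 (3-methylbut-2-enal, prenal)
Product: 5, (±)-1-[5-bromo-2-methoxy-3-(3-methylbut-2-en-1-yl)phenyl]-3-methylbut-2-en-1-ol
Conditions: n-BuLi (1.05 equiv), Et2O, −78 °C; then 4, −78 → 0 °C
Reagents that add atoms: prenal (4), CC(C)=CC=O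
Why: Br/Li exchange favours the bromine ortho to OMe (the more stabilised aryllithium), which adds 1,2 to the enal; the carbinol centre is racemic and is destroyed in step 3.

**Step 3**
Reactants: 5
Product: 6, 5-bromo-2-methoxy-1-[(1E)-3-methylbuta-1,3-dien-1-yl]-3-(3-methylbut-2-en-1-yl)benzene
Conditions: PPTS (10 mol %), toluene, 4 Å MS, BHT (trace), 70 °C
Reagents that add atoms: none
Why: acid-catalysed 1,4-dehydration (E1) through the benzylic/allylic cation, which can only lose a methyl proton, gives the aryl-conjugated diene; the E geometry is the thermodynamic styrenyl isomer.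

**Step 4**
Reactants: 6
Product: 7, {4-methoxy-3-[(1E)-3-methylbuta-1,3-dien-1-yl]-5-(3-methylbut-2-en-1-yl)phenyl}boronic acid
Conditions: B(Oi-Pr)3 (1.5 equiv), n-BuLi (1.1 equiv), THF/toluene, −78 °C → rt (in situ quench); aq NH4Cl, pH ≈ 5
Reagents that add atoms: triisopropyl borate, CC(C)OB(OC(C)C)OC(C)C; water, O
Why: Br/Li exchange at −78 °C is faster than carbolithiation of the diene, and the aryllithium is trapped at once by the borate (lithiation–borylation); mild hydrolysis gives the boronic acid.

**Step 5**
Reactants: 8 (5,7-dihydroxy-4H-chromen-4-one)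
Product: 9, 5,7-bis[(tert-butyldimethylsilyl)oxy]-4H-chromen-4-one
Conditions: TBSOTf (2.6 equiv), 2,6-lutidine (4 equiv), CH2Cl2, 0 °C → rt
Reagents that add atoms: TBSOTf, CC(C)(C)[Si](C)(C)OS(=O)(=O)C(F)(F)F
Why: the silyl triflate silylates both the free 7-OH and the hydrogen-bonded 5-OH, removing acidic phenols that would deactivate the enone in the Rh step.

**Step 6**
Reactants: 9 (1.0 equiv), 7 (1.5 equiv)
Product: 10, (2S)-5,7-bis[(tert-butyldimethylsilyl)oxy]-2-{4-methoxy-3-[(1E)-3-methylbuta-1,3-dien-1-yl]-5-(3-methylbut-2-en-1-yl)phenyl}-2,3-dihydro-4H-chromen-4-one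
Conditions: [Rh(OH)(cod)]2 (2.5 mol %), (S)-MeO-F12-BIPHEP (5.5 mol %), toluene/H2O 10:1, 50 °C, no added base
Reagents that add atoms: none (the aryl group comes from 7; B(OH)2 is lost)
Why: Hayashi–Miyaura Rh-catalysed asymmetric 1,4-addition; the aryl–Rh(bisphosphine) species inserts the chromone C2=C3 on one enantioface to set C2 as S, and base-free conditions avoid retro-oxa-Michael ring opening. The bisphosphine should outcompete the substrate diene for Rh.

**Step 7**
Reactants: 10
Product: 11, (2S)-5,7-dihydroxy-2-{4-methoxy-3-[(1E)-3-methylbuta-1,3-dien-1-yl]-5-(3-methylbut-2-en-1-yl)phenyl}-2,3-dihydro-4H-chromen-4-one (target)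
Conditions: TBAF (2.5 equiv), AcOH (3 equiv), THF, 0 °C
Reagents that add atoms: none
Why: fluoride cleaves the aryl silyl ethers; AcOH buffering prevents phenoxide/enolate-driven ring opening (racemisation at C2), and no strong acid touches the diene or prenyl group. Any material that lost the labile 5-O-TBS in step 6 converges here.

## Compound list

1 | 2,4,6-tribromoanisole | COc1c(Br)cc(Br)cc1Br | starting material
2 | prenyl bromide (1-bromo-3-methylbut-2-ene) | CC(C)=CCBr | starting material
3 | 1,5-dibromo-2-methoxy-3-(3-methylbut-2-en-1-yl)benzene | COc1c(Br)cc(Br)cc1CC=C(C)C | intermediate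
4 | 3-methylbut-2-enal (prenal) | CC(C)=CC=O | starting material
5 | (±)-1-[5-bromo-2-methoxy-3-(3-methylbut-2-en-1-yl)phenyl]-3-methylbut-2-en-1-ol | COc1c(C(O)C=C(C)C)cc(Br)cc1CC=C(C)C | intermediate
6 | 5-bromo-2-methoxy-1-[(1E)-3-methylbuta-1,3-dien-1-yl]-3-(3-methylbut-2-en-1-yl)benzene | COc1c(/C=C/C(C)=C)cc(Br)cc1CC=C(C)C | intermediate
7 | {4-methoxy-3-[(1E)-3-methylbuta-1,3-dien-1-yl]-5-(3-methylbut-2-en-1-yl)phenyl}boronic acid | COc1c(/C=C/C(C)=C)cc(B(O)O)cc1CC=C(C)C | intermediate
8 | 5,7-dihydroxy-4H-chromen-4-one | O=c1ccoc2cc(O)cc(O)c12 | starting material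
9 | 5,7-bis[(tert-butyldimethylsilyl)oxy]-4H-chromen-4-one | O=c1ccoc2cc(O[Si](C)(C)C(C)(C)C)cc(O[Si](C)(C)C(C)(C)C)c12 | intermediate
10 | (2S)-5,7-bis(TBS-oxy) flavanone carrying the full B ring | C=C(C)/C=C/c1cc([C@@H]2CC(=O)c3c(O[Si](C)(C)C(C)(C)C)cc(O[Si](C)(C)C(C)(C)C)cc3O2)cc(CC=C(C)C)c1OC | intermediate
11 | (2S)-5,7-dihydroxy-4'-methoxy-3'-prenyl-5'-[(E)-3-methylbuta-1,3-dienyl]flavanone | C=C(C)/C=C/c1cc([C@@H]2CC(=O)c3c(O)cc(O)cc3O2)cc(CC=C(C)C)c1OC | target

## Summary

Total steps: 7. Longest linear sequence: 6 (steps 1–4, 6, 7); step 5 is a one-step side branch.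

Steps most likely to fail:

1. **Step 6 (Rh 1,4-addition).** The bis-silyloxy chromone is an electron-rich, hindered acceptor, and the diene could bind Rh or be arylated while the boronic acid protodeboronates. Fallback: abandon the conjugate addition for a chalcone route. Trap the aryllithium from 6 with DMF to give the aldehyde, run a Claisen–Schmidt condensation with 2'-hydroxy-4',6'-bis(MOM-oxy)acetophenone, cyclise to the racemic flavanone, and obtain the 2S enantiomer by asymmetric-transfer-hydrogenation kinetic resolution (Rh or Ru/TsDPEN).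

2. **Step 2 (ortho versus para Br/Li exchange).** Selectivity between the two remaining bromines may be incomplete. Fallback: redesign the B ring from 2,6-dibromo-4-chloroanisole. The two ortho bromines are then equivalent, so no regiochemical choice arises, and the para position is borylated last by Pd catalysis on the aryl chloride (XPhos-Pd, B2(OH)4).

3. **Step 3 (cationic dehydration).** The diene may oligomerise or the prenyl group may isomerise under acid. Fallback: make the diene by C–C coupling instead of elimination. Quench the ortho-aryllithium with I2 and run an iodide-selective Suzuki coupling with (E)-3-methylbuta-1,3-dienyl pinacol boronate, made by hydroboration of 2-methylbut-1-en-3-yne.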